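Locants: 2–8 and 1'–6' are the apigenin unit, 2''–8'' and 1'''–6''' the 7-methoxyflavone unit. The retrosynthesis first cuts the four benzyl ethers and the chelated 5''-methyl ether, then, in one event, the C3''–C3' bond together with the O1''–C2'' bond of pyranone ring C of the methoxyflavone unit.
Enabling feature: in that ring C, the ring oxygen O1'' (on C2'') and the aryl carbon C3' (on C3'') stand trans across C2''=C3'', and C2''=C3''–C4''=O is the skeleton of an ynone. This is the footprint of an anti oxy-arylation of a C2''≡C3'' triple bond by an ortho phenoxide (future O1'') and an arylpalladium species (future C3').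
The cut gives an open-chain ortho-hydroxyaryl ynone (from 2-hydroxy-4,6-dimethoxybenzaldehyde and 4-benzyloxyphenylacetylene, C4''–C3'' bond) and tri-O-benzyl-3'-iodoapigenin (from a 2'-hydroxychalcone, aldol C=C bond and O1–C2 bond).
Forward: rings A and B of the apigenin unit are joined by Claisen–Schmidt condensation and its ring C is closed oxidatively. Rings A and B of the second unit are joined as the ynone, whose ring C is closed in the fragment union, and a Lewis-acid global deprotection ends the route.
Stereochemistry: the target has no stereocentre; the E-alkene of the chalcone and the racemic carbinol of the propargylic alcohol are both erased on the way.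

Key step: step 7

Remark: the four starting materials 1, 3, 7 and 8 are taken as catalogue compounds.

Step 1
Reactants: 1 1-(2,4,6-trihydroxyphenyl)ethan-1-one
Product: 2 1-[2,4-bis(benzyloxy)-6-hydroxyphenyl]ethan-1-one
Conditions: BnBr (2.1 equiv), K2CO3, DMF, 0 °C → rt
Reagents that add atoms: benzyl bromide, BrCc1ccccc1
Why: Williamson etherification should stop at the dibenzyl ether because the last hydroxyl is hydrogen-bonded to the ketone carbonyl and is much less reactive.

Step 2
Reactants: 3 4-hydroxy-3-iodobenzaldehyde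
Product: 4 4-(benzyloxy)-3-iodobenzaldehyde
Conditions: BnBr, K2CO3, DMF, rt
Reagents that add atoms: benzyl bromide, BrCc1ccccc1
Why: Williamson etherification of an acidic para-formyl phenol is routine and leaves the aryl iodide and the aldehyde untouched.

Step 3
Reactants: 2 1-[2,4-bis(benzyloxy)-6-hydroxyphenyl]ethan-1-one; 4 4-(benzyloxy)-3-iodobenzaldehyde
Product: 5 (E)-1-[2,4-bis(benzyloxy)-6-hydroxyphenyl]-3-[4-(benzyloxy)-3-iodophenyl]prop-2-en-1-one
Conditions: KOH (50% aq), EtOH/THF, rt
Reagents that add atoms: none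
Why: Claisen–Schmidt condensation of a 2'-hydroxyacetophenone with a non-enolisable aryl aldehyde should give the E-chalcone by aldol addition and E1cB loss of water.

Step 4
Reactants: 5 (E)-1-[2,4-bis(benzyloxy)-6-hydroxyphenyl]-3-[4-(benzyloxy)-3-iodophenyl]prop-2-en-1-one
Product: 6 5,7-bis(benzyloxy)-2-[4-(benzyloxy)-3-iodophenyl]-4H-chromen-4-one
Conditions: I2 (10 mol%), DMSO, 120 °C
Reagents that add atoms: none
Why: Iodine-catalysed oxidative cyclisation of a 2'-hydroxychalcone in DMSO (oxa-Michael closure, α-iodination, loss of HI, reoxidation of iodide by DMSO) is the standard flavone synthesis and is expected to tolerate the aryl iodide and the benzyl ethers.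

Step 5
Reactants: 7 2-hydroxy-4,6-dimethoxybenzaldehyde; 8 1-(benzyloxy)-4-ethynylbenzene
Product: 10 2-{3-[4-(benzyloxy)phenyl]-1-hydroxyprop-2-yn-1-yl}-3,5-dimethoxyphenol (racemic), via lithium [4-(benzyloxy)phenyl]ethynide 9 (not isolated)
Conditions: 8 (2.5 equiv), n-BuLi (2.4 equiv), THF, –78 °C; then 7, –78 → 0 °C; aq NH4Cl
Reagents that add atoms: none
Why: 1,2-Addition of a lithium acetylide to a salicylaldehyde, with one sacrificial equivalent of acetylide deprotonating the phenol, is an established entry to ortho-hydroxyaryl propargylic alcohols; the carbinol centre forms racemic and is removed in step 6.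

Step 6
Reactants: 10 2-{3-[4-(benzyloxy)phenyl]-1-hydroxyprop-2-yn-1-yl}-3,5-dimethoxyphenol
Product: 11 3-[4-(benzyloxy)phenyl]-1-(2-hydroxy-4,6-dimethoxyphenyl)prop-2-yn-1-one
Conditions: activated MnO2 (15 equiv), CH2Cl2, rt
Reagents that add atoms: none
Why: Activated MnO2 oxidises benzylic–propargylic alcohols selectively under neutral conditions, and the ynone formed is stabilised by the hydrogen bond between its carbonyl and the ortho hydroxyl.

Step 7
Reactants: 11 3-[4-(benzyloxy)phenyl]-1-(2-hydroxy-4,6-dimethoxyphenyl)prop-2-yn-1-one; 6 5,7-bis(benzyloxy)-2-[4-(benzyloxy)-3-iodophenyl]-4H-chromen-4-one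
Product: 13 5,7-bis(benzyloxy)-2-{4-(benzyloxy)-3-[2-(4-(benzyloxy)phenyl)-5,7-dimethoxy-4-oxo-4H-chromen-3-yl]phenyl}-4H-chromen-4-one, via sodium 2-{3-[4-(benzyloxy)phenyl]prop-2-ynoyl}-3,5-dimethoxyphenolate 12 (not isolated)
Conditions: 11 (1.2 equiv), NaH (1.2 equiv), THF, 0 °C; then slow addition to 6, Pd(PPh3)4 (5 mol%), THF, 60 °C
Reagents that add atoms: none
Why: Proposed new method: oxidative addition of iodide 6 to zerovalent palladium should give an arylpalladium iodide that binds the ynone triple bond of 12, after which the ortho phenoxide attacks the β-alkyne carbon anti to palladium and the resulting 3-chromonyl(aryl)palladium species reductively eliminates, so that O1''–C2'' and C3''–C3' form in one catalytic turnover. The closest known reaction type is the Cacchi-type oxypalladation/reductive elimination of ortho-alkynylphenols with aryl halides to 2,3-disubstituted benzofurans, and the same 6-endo oxygen attack on an electrophile-activated ortho-oxygenated aryl ynone is known with iodine electrophiles (3-iodoflavone formation). Pyranone ring C is closed in the 6-endo-dig mode and no stereocentre is formed. The step needs 6-endo over 5-exo closure, which the ynone polarisation should secure, since the β-carbon is the Michael terminus and carries the cation-stabilising 4-benzyloxyphenyl group while palladium ends on the carbon α to the carbonyl. It also needs arylative over protonative cyclisation, which the proton-free sodium phenoxide should secure, because ring closure without palladium would have to generate a non-stabilised in-plane vinyl anion at C3''. Anti addition is the only geometry that places O1'' and the incoming aryl group trans across C2''=C3'', as ring C demands.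

Step 8
Reactants: 13 5,7-bis(benzyloxy)-2-{4-(benzyloxy)-3-[2-(4-(benzyloxy)phenyl)-5,7-dimethoxy-4-oxo-4H-chromen-3-yl]phenyl}-4H-chromen-4-one
Product: 14 5,7-dihydroxy-2-{4-hydroxy-3-[5-hydroxy-2-(4-hydroxyphenyl)-7-methoxy-4-oxo-4H-chromen-3-yl]phenyl}-4H-chromen-4-one
Conditions: BCl3 (1 M in CH2Cl2, 12 equiv), C6HMe5 (8 equiv), CH2Cl2, –78 °C → rt; then aq HCl
Reagents that add atoms: none
Why: Lewis-acid ether cleavage should remove the four aryl benzyl ethers at low temperature (benzyl cation trapped by pentamethylbenzene in a Friedel–Crafts reaction) and, on warming, the 5''-methyl ether through a six-membered boron chelate with the C4'' carbonyl, whereas the non-chelated 7''-methyl ether is inert to BCl3 at room temperature.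

Compound list
1 | 1-(2,4,6-trihydroxyphenyl)ethan-1-one (2',4',6'-trihydroxyacetophenone) | CC(=O)c1c(O)cc(O)cc1O | starting material
2 | 1-[2,4-bis(benzyloxy)-6-hydroxyphenyl]ethan-1-one | CC(=O)c1c(O)cc(OCc2ccccc2)cc1OCc1ccccc1 | intermediate
3 | 4-hydroxy-3-iodobenzaldehyde | O=Cc1ccc(O)c(I)c1 | starting material
4 | 4-(benzyloxy)-3-iodobenzaldehyde | O=Cc1ccc(OCc2ccccc2)c(I)c1 | intermediate
5 | (E)-1-[2,4-bis(benzyloxy)-6-hydroxyphenyl]-3-[4-(benzyloxy)-3-iodophenyl]prop-2-en-1-one | O=C(/C=C/c1ccc(OCc2ccccc2)c(I)c1)c1c(O)cc(OCc2ccccc2)cc1OCc1ccccc1 | intermediate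
6 | 5,7-bis(benzyloxy)-2-[4-(benzyloxy)-3-iodophenyl]-4H-chromen-4-one | O=c1cc(-c2ccc(OCc3ccccc3)c(I)c2)oc2cc(OCc3ccccc3)cc(OCc3ccccc3)c12 | intermediate
7 | 2-hydroxy-4,6-dimethoxybenzaldehyde | COc1cc(O)c(C=O)c(OC)c1 | starting material
8 | 1-(benzyloxy)-4-ethynylbenzene | C#Cc1ccc(OCc2ccccc2)cc1 | starting material
9 | lithium [4-(benzyloxy)phenyl]ethynide (not isolated) | [Li]C#Cc1ccc(OCc2ccccc2)cc1 | intermediate
10 | 2-{3-[4-(benzyloxy)phenyl]-1-hydroxyprop-2-yn-1-yl}-3,5-dimethoxyphenol (racemic) | COc1cc(O)c(C(O)C#Cc2ccc(OCc3ccccc3)cc2)c(OC)c1 | intermediate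
11 | 3-[4-(benzyloxy)phenyl]-1-(2-hydroxy-4,6-dimethoxyphenyl)prop-2-yn-1-one | COc1cc(O)c(C(=O)C#Cc2ccc(OCc3ccccc3)cc2)c(OC)c1 | intermediate
12 | sodium 2-{3-[4-(benzyloxy)phenyl]prop-2-ynoyl}-3,5-dimethoxyphenolate (not isolated) | COc1cc([O-])c(C(=O)C#Cc2ccc(OCc3ccccc3)cc2)c(OC)c1.[Na+] | intermediate
13 | 5,7-bis(benzyloxy)-2-{4-(benzyloxy)-3-[2-(4-(benzyloxy)phenyl)-5,7-dimethoxy-4-oxo-4H-chromen-3-yl]phenyl}-4H-chromen-4-one | COc1cc(OC)c2c(=O)c(-c3cc(-c4cc(=O)c5c(OCc6ccccc6)cc(OCc6ccccc6)cc5o4)ccc3OCc3ccccc3)c(-c3ccc(OCc4ccccc4)cc3)oc2c1 | intermediate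
14 | 5,7-dihydroxy-2-{4-hydroxy-3-[5-hydroxy-2-(4-hydroxyphenyl)-7-methoxy-4-oxo-4H-chromen-3-yl]phenyl}-4H-chromen-4-one (CNP0284832.0) | COc1cc(O)c2c(=O)c(-c3cc(-c4cc(=O)c5c(O)cc(O)cc5o4)ccc3O)c(-c3ccc(O)cc3)oc2c1 | target

Total step count: 8. Longest linear sequence: 5 steps (steps 1, 3, 4, 7, 8); the ynone branch reaches the target in 4 steps (steps 5, 6, 7, 8).

Steps most likely to fail

Step 7 (proposed new method). What may go wrong: protonative 6-endo or 5-exo cyclisation of the phenoxide by adventitious proton sources, or syn carbopalladation of the ynone outrunning anti oxypalladation. Either way ring C would close without the aryl group, or the aryl group would enter without the correct ring closure. The fallback uses known chemistry, sets out from 11 and 6 and comes back at 13. Ynone 11 is cyclised with Et2NH in DMF (amine conjugate addition, 6-endo closure, loss of the amine) to 2-[4-(benzyloxy)phenyl]-5,7-dimethoxy-4H-chromen-4-one F1. F1 is lithiated at C3 with LiN(i-Pr)2 in THF at –78 °C and quenched with I2 to give 2-[4-(benzyloxy)phenyl]-3-iodo-5,7-dimethoxy-4H-chromen-4-one F2. Iodide 6 is converted by Miyaura borylation (B2pin2, PdCl2(dppf), KOAc, dioxane, 90 °C) into 5,7-bis(benzyloxy)-2-[4-(benzyloxy)-3-(4,4,5,5-tetramethyl-1,3,2-dioxaborolan-2-yl)phenyl]-4H-chromen-4-one F3. Suzuki–Miyaura coupling of F2 with F3 (Pd(PPh3)4, K2CO3, DMF/H2O, 90 °C) should then give 13.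

Step 5. What may go wrong: sluggish addition to the deactivated phenoxide-aldehyde, and ionisation of the very electron-rich benzylic–propargylic diol (loss of water towards an ortho-quinone methide) during work-up or the following oxidation. The fallback sets out from 7 and comes back at 11, so it also bypasses step 6 in its unprotected form. Phenol 7 is protected with MOMCl and i-Pr2NEt in CH2Cl2 as 2,4-dimethoxy-6-(methoxymethoxy)benzaldehyde F4. Addition of lithium acetylide 9 (1.2 equiv, THF, –78 °C) gives 3-[4-(benzyloxy)phenyl]-1-[2,4-dimethoxy-6-(methoxymethoxy)phenyl]prop-2-yn-1-ol F5. MnO2 oxidation gives 3-[4-(benzyloxy)phenyl]-1-[2,4-dimethoxy-6-(methoxymethoxy)phenyl]prop-2-yn-1-one F6. Brief treatment with HCl in MeOH/THF at room temperature removes the acetal ortho to the carbonyl and should deliver 11.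

Step 8. What may go wrong: incomplete cleavage of the chelated 5''-methyl ether, slow erosion of the 7''-methyl ether under the large excess of BCl3, or Friedel–Crafts re-benzylation of the phloroglucinol-type rings. The fallback sets out from 13 and comes back at 14, and separates the two tasks by reaction type. Hydrogenolysis (H2, Pd/C, THF/MeOH, rt) removes the four benzyl groups to give 5,7-dihydroxy-2-{4-hydroxy-3-[2-(4-hydroxyphenyl)-5,7-dimethoxy-4-oxo-4H-chromen-3-yl]phenyl}-4H-chromen-4-one F7. A chelation-controlled mono-demethylation with AlCl3 in MeCN then cleaves only the methyl ether peri to the C4'' carbonyl and should give 14.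

Further compounds
F1 | step 7 | 2-[4-(benzyloxy)phenyl]-5,7-dimethoxy-4H-chromen-4-one | COc1cc(OC)c2c(=O)cc(-c3ccc(OCc4ccccc4)cc3)oc2c1
F2 | step 7 | 2-[4-(benzyloxy)phenyl]-3-iodo-5,7-dimethoxy-4H-chromen-4-one | COc1cc(OC)c2c(=O)c(I)c(-c3ccc(OCc4ccccc4)cc3)oc2c1
F3 | step 7 | 5,7-bis(benzyloxy)-2-[4-(benzyloxy)-3-(4,4,5,5-tetramethyl-1,3,2-dioxaborolan-2-yl)phenyl]-4H-chromen-4-one | O=c1cc(-c2ccc(OCc3ccccc3)c(B3OC(C)(C)C(C)(C)O3)c2)oc2cc(OCc3ccccc3)cc(OCc3ccccc3)c12
F4 | step 5 | 2,4-dimethoxy-6-(methoxymethoxy)benzaldehyde | COCOc1cc(OC)cc(OC)c1C=O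
F5 | step 5 | 3-[4-(benzyloxy)phenyl]-1-[2,4-dimethoxy-6-(methoxymethoxy)phenyl]prop-2-yn-1-ol (racemic) | COCOc1cc(OC)cc(OC)c1C(O)C#Cc1ccc(OCc2ccccc2)cc1
F6 | step 5 | 3-[4-(benzyloxy)phenyl]-1-[2,4-dimethoxy-6-(methoxymethoxy)phenyl]prop-2-yn-1-one | COCOc1cc(OC)cc(OC)c1C(=O)C#Cc1ccc(OCc2ccccc2)cc1
F7 | step 8 | 5,7-dihydroxy-2-{4-hydroxy-3-[2-(4-hydroxyphenyl)-5,7-dimethoxy-4-oxo-4H-chromen-3-yl]phenyl}-4H-chromen-4-one | COc1cc(OC)c2c(=O)c(-c3cc(-c4cc(=O)c5c(O)cc(O)cc5o4)ccc3O)c(-c3ccc(O)cc3)oc2c1
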